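**Strategy.** The route builds the quinone last. The 2-methyl-6-alkyl-1,4-benzoquinone ring (C1 carbonyl flanked by the methyl-bearing C2 and the chain-bearing C6, with C3 and C5 unsubstituted) is the signature of a Dötz benzannulation. A propenyl(methoxy)carbene chromium complex supplies C2–C4, a CO ligand supplies C1, and the terminal alkyne of an acyclic enyne supplies C5 and C6. In one operation the alkyne inserts, CO inserts and a 6π electrocyclisation of the dienylketene closes the ring at C1–C2; oxidative work-up gives the quinone. The precursor is an open-chain 1,4-enyne already carrying the (R)-butenolide, made by two Johnson–Claisen iterations and a proline aminoxylation/Z-olefination.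

Key step: step 11

Remark: the stereocentre (C5 of the furanone) is read as (R) from the SMILES. The carbinol centres of 3 and 8 are made racemic on purpose, because each is erased by the rearrangement that follows.

Step 1
Reactants: 1 methacrolein; 2 propargyl bromide
Product: 3 rac-2-methylhex-1-en-5-yn-3-ol
Conditions: Zn dust, THF/sat. aq NH4Cl, 0 °C to rt
Reagents that add atoms: none
Why: Barbier-type zinc propargylation, in which the allenylzinc bromide formed in the flask adds to the aldehyde carbonyl through an SE2′ transition state to give the homopropargylic alcohol; the new carbinol centre is racemic and is destroyed in step 2.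

Step 2
Reactants: 3 rac-2-methylhex-1-en-5-yn-3-ol; 4 triethyl orthoacetate
Product: 5 ethyl (4E)-4-methyloct-4-en-7-ynoate
Conditions: neat 4 (excess), EtCO2H (cat.), 140 °C, EtOH distilled off
Reagents that add atoms: none
Why: Johnson–Claisen (orthoester Claisen) rearrangement, in which the mixed ketene acetal rearranges through a chair transition state with the propargyl-bearing carbinol substituent pseudo-equatorial, which should set the E trisubstituted alkene and erases the carbinol centre.

Step 3
Reactants: 5 ethyl (4E)-4-methyloct-4-en-7-ynoate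
Product: 6 (4E)-4-methyloct-4-en-7-ynal
Conditions: i-Bu2AlH (1.1 equiv), CH2Cl2, −78 °C; then MeOH, aq potassium sodium tartrate
Reagents that add atoms: none
Why: Partial reduction of an ester with diisobutylaluminium hydride, where the tetrahedral aluminium hemiacetal persists at −78 °C and releases the aldehyde only on work-up, the alkyne and alkene being inert.

Step 4
Reactants: 6 (4E)-4-methyloct-4-en-7-ynal; 7 isopropenylmagnesium bromide
Product: 8 rac-(6E)-2,6-dimethyldeca-1,6-dien-9-yn-3-ol
Conditions: THF, −78 to 0 °C; then sat. aq NH4Cl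
Reagents that add atoms: none
Why: Grignard 1,2-addition of an alkenylmagnesium halide to an aldehyde, which at low temperature is faster than deprotonation of the alkyne C–H; the new carbinol centre is racemic and is destroyed in step 5.

Step 5
Reactants: 8 rac-(6E)-2,6-dimethyldeca-1,6-dien-9-yn-3-ol; 4 triethyl orthoacetate
Product: 9 ethyl (4E,8E)-4,8-dimethyldodeca-4,8-dien-11-ynoate
Conditions: neat 4 (excess), EtCO2H (cat.), 140 °C, EtOH distilled off
Reagents that add atoms: none
Why: Second Johnson–Claisen rearrangement, whose chair transition state with the chain pseudo-equatorial should again give the E trisubstituted alkene, the remote alkene and the alkyne being spectators.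

Step 6
Reactants: 9 ethyl (4E,8E)-4,8-dimethyldodeca-4,8-dien-11-ynoate
Product: 10 (4E,8E)-4,8-dimethyldodeca-4,8-dien-11-ynal
Conditions: i-Bu2AlH (1.1 equiv), CH2Cl2, −78 °C; then MeOH, aq potassium sodium tartrate
Reagents that add atoms: none
Why: Partial ester reduction with diisobutylaluminium hydride as in step 3, stopping at the aldehyde because the aluminium hemiacetal does not collapse at −78 °C.

Step 7
Reactants: 11 methyl 2-[bis(2,2,2-trifluoroethoxy)phosphoryl]acetate; 12 5-bromo-2-methylpent-2-ene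
Product: 13 rac-methyl 2-[bis(2,2,2-trifluoroethoxy)phosphoryl]-6-methylhept-5-enoate
Conditions: NaH, DMSO, rt; then 12, NaI (cat.), 50 °C
Reagents that add atoms: none
Why: SN2 C-alkylation of the stabilised phosphonoacetate carbanion by a primary bromide with iodide (Finkelstein) catalysis, an excess of 11 limiting dialkylation; the new centre is racemic and is lost in the olefination.

Step 8
Reactants: 10 (4E,8E)-4,8-dimethyldodeca-4,8-dien-11-ynal; 13 rac-methyl 2-[bis(2,2,2-trifluoroethoxy)phosphoryl]-6-methylhept-5-enoate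
Product: 15 methyl (2Z,4R,6E,10E)-4-(anilinooxy)-6,10-dimethyl-2-(4-methylpent-3-en-1-yl)tetradeca-2,6,10-trien-13-ynoate, via α-anilinooxy aldehyde 14 (not isolated)
Conditions: L-proline (20 mol%), PhNO, MeCN, −20 °C; then added to 13, KN(SiMe3)2, 18-crown-6, THF, −78 °C
Reagents that add atoms: nitrosobenzene, O=Nc1ccccc1
Why: Proline-catalysed enantioselective α-aminoxylation followed in the same pot by a Still–Gennari Horner–Wadsworth–Emmons olefination: the E-enamine of L-proline is attacked by the oxygen of nitrosobenzene held by the carboxylic acid, which should set the (R) centre, and the trifluoroethyl phosphonate should give the Z trisubstituted enoate under kinetic control.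

Step 9
Reactants: 15 methyl (2Z,4R,6E,10E)-4-(anilinooxy)-6,10-dimethyl-2-(4-methylpent-3-en-1-yl)tetradeca-2,6,10-trien-13-ynoate
Product: 17 (5R)-5-[(2E,6E)-2,6-dimethyldeca-2,6-dien-9-yn-1-yl]-3-(4-methylpent-3-en-1-yl)furan-2(5H)-one, via Z-hydroxy ester 16 (not isolated)
Conditions: Cu(OAc)2 (30 mol%), EtOH, rt, Ar; then TsOH·H2O (cat.), CH2Cl2, rt
Reagents that add atoms: none
Why: Copper-catalysed N–O cleavage of the anilinooxy group frees the allylic hydroxyl, which lactonises onto the cis ester by acid-catalysed transesterification; the C–O bond at the stereocentre is never broken, so the (R) configuration is retained.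

Step 10
Reactants: 18 (E)-1-bromoprop-1-ene; 19 Cr(CO)6
Product: 22 pentacarbonyl[(2E)-1-methoxybut-2-en-1-ylidene]chromium, via (E)-prop-1-enyllithium 20 (not isolated), via lithium acylchromate 21 (not isolated)
Conditions: t-BuLi (2 equiv), Et2O, −78 °C; then 19, 0 °C to rt; then Me3OBF4, CH2Cl2/H2O, 0 °C
Reagents that add atoms: trimethyloxonium tetrafluoroborate, C[O+](C)C.F[B-](F)(F)F
Why: Fischer carbene synthesis: bromine–lithium exchange with retention of alkene geometry, addition of the alkenyllithium to a CO ligand of Cr(CO)6, and O-methylation of the acylchromate with a Meerwein salt.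

Step 11
Reactants: 17 (5R)-5-[(2E,6E)-2,6-dimethyldeca-2,6-dien-9-yn-1-yl]-3-(4-methylpent-3-en-1-yl)furan-2(5H)-one; 22 pentacarbonyl[(2E)-1-methoxybut-2-en-1-ylidene]chromium
Product: 25 yezoquinolide, via dienylketene chromium complex 23 (not isolated), via methoxyphenol chromium complex 24 (not isolated)
Conditions: 22 (1.5 equiv), THF (dilute), 50 °C, Ar; then (NH4)2Ce(NO3)6 (excess), MeCN/H2O, 0 °C
Reagents that add atoms: water, O
Why: Dötz benzannulation, a formal (3+2+1) cycloaddition, with oxidative work-up: loss of one CO from 22 lets the terminal alkyne of 17 insert into the Cr=C bond with its unsubstituted carbon joining the carbene carbon, and CO insertion then gives the chromium-bound dienylketene 23. The six-membered carbocycle closes by thermal 6π electrocyclisation of 23, in which the ketene carbon (the later C1 carbonyl) bonds to the methyl-bearing terminus of the former propenyl group (the later C2); tautomerisation gives the phenol complex 24. (NH4)2Ce(NO3)6 then oxidises off the Cr(CO)3 fragment and oxidatively demethylates the 4-methoxyphenol, water delivering the C4 oxygen, to give the quinone. No stereocentre is formed and the (R) centre of the furanone is not touched, since the conditions are neutral and then acidic. The step needs regioselective alkyne insertion, secured by the terminal alkyne, whose substituent ends next to the phenolic carbon and so gives the 2,6-disubstituted ring, and chemoselectivity for the alkyne over the butenolide and the trisubstituted alkenes, secured by alkyne insertion running at 50 °C, well below the temperature of carbene transfer to alkenes. The alkenyl carbene in THF favours CO insertion and cyclisation over furan or cyclopentadiene by-products.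

**Compound list**

1 | methacrolein (2-methylprop-2-enal) | CC(=C)C=O | starting material
2 | propargyl bromide (3-bromoprop-1-yne) | C#CCBr | starting material
3 | rac-2-methylhex-1-en-5-yn-3-ol | C=C(C)C(O)CC#C | intermediate
4 | triethyl orthoacetate | CCOC(C)(OCC)OCC | starting material
5 | ethyl (4E)-4-methyloct-4-en-7-ynoate | CCOC(=O)CC/C(C)=C/CC#C | intermediate
6 | (4E)-4-methyloct-4-en-7-ynal | O=CCC/C(C)=C/CC#C | intermediate
7 | isopropenylmagnesium bromide | CC(=C)[Mg]Br | starting material
8 | rac-(6E)-2,6-dimethyldeca-1,6-dien-9-yn-3-ol | C=C(C)C(O)CC/C(C)=C/CC#C | intermediate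
9 | ethyl (4E,8E)-4,8-dimethyldodeca-4,8-dien-11-ynoate | CCOC(=O)CC/C(C)=C/CC/C(C)=C/CC#C | intermediate
10 | (4E,8E)-4,8-dimethyldodeca-4,8-dien-11-ynal | O=CCC/C(C)=C/CC/C(C)=C/CC#C | intermediate
11 | methyl 2-[bis(2,2,2-trifluoroethoxy)phosphoryl]acetate | COC(=O)CP(=O)(OCC(F)(F)F)OCC(F)(F)F | starting material
12 | 5-bromo-2-methylpent-2-ene | CC(C)=CCCBr | starting material
13 | rac-methyl 2-[bis(2,2,2-trifluoroethoxy)phosphoryl]-6-methylhept-5-enoate | COC(=O)C(CCC=C(C)C)P(=O)(OCC(F)(F)F)OCC(F)(F)F | intermediate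
14 | (2R,4E,8E)-2-(anilinooxy)-4,8-dimethyldodeca-4,8-dien-11-ynal | O=C[C@H](ONc1ccccc1)C/C(C)=C/CC/C(C)=C/CC#C | intermediate
15 | methyl (2Z,4R,6E,10E)-4-(anilinooxy)-6,10-dimethyl-2-(4-methylpent-3-en-1-yl)tetradeca-2,6,10-trien-13-ynoate | COC(=O)/C(CCC=C(C)C)=C\[C@H](ONc1ccccc1)C/C(C)=C/CC/C(C)=C/CC#C | intermediate
16 | methyl (2Z,4R,6E,10E)-4-hydroxy-6,10-dimethyl-2-(4-methylpent-3-en-1-yl)tetradeca-2,6,10-trien-13-ynoate | COC(=O)/C(CCC=C(C)C)=C\[C@H](O)C/C(C)=C/CC/C(C)=C/CC#C | intermediate
17 | (5R)-5-[(2E,6E)-2,6-dimethyldeca-2,6-dien-9-yn-1-yl]-3-(4-methylpent-3-en-1-yl)furan-2(5H)-one | CC(C)=CCCC1=C[C@@H](C/C(C)=C/CC/C(C)=C/CC#C)OC1=O | intermediate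
18 | (E)-1-bromoprop-1-ene | C/C=C/Br | starting material
19 | chromium hexacarbonyl, Cr(CO)6 | O=C=[Cr](=C=O)(=C=O)(=C=O)(=C=O)=C=O | starting material
20 | (E)-prop-1-enyllithium | [Li]/C=C/C | intermediate
21 | lithium pentacarbonyl[(2E)-1-oxidobut-2-en-1-ylidene]chromate | [Li+].[O-]C(/C=C/C)=[Cr](=C=O)(=C=O)(=C=O)(=C=O)=C=O | intermediate
22 | pentacarbonyl[(2E)-1-methoxybut-2-en-1-ylidene]chromium | COC(/C=C/C)=[Cr](=C=O)(=C=O)(=C=O)(=C=O)=C=O | intermediate
23 | Cr(CO)3 complex of the dienylketene (3E,5E)-4-methoxy-2-{(2E,6E)-3,7-dimethyl-8-[(2R)-4-(4-methylpent-3-en-1-yl)-5-oxo-2,5-dihydrofuran-2-yl]octa-2,6-dien-1-yl}hepta-1,3,5-trien-1-one (π-bound metal fragment written as a second component) | C/C=C/C(OC)=C\C(=C=O)C/C=C(C)/CC/C=C(C)/C[C@H]1OC(=O)C(CCC=C(C)C)=C1.[Cr](=C=O)(=C=O)=C=O | intermediate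
24 | Cr(CO)3 complex of (5R)-5-[(2E,6E)-8-(2-hydroxy-5-methoxy-3-methylphenyl)-2,6-dimethylocta-2,6-dien-1-yl]-3-(4-methylpent-3-en-1-yl)furan-2(5H)-one (π-bound metal fragment written as a second component) | CC(C)=CCCC1=C[C@@H](C/C(C)=C/CC/C(C)=C/Cc2cc(OC)cc(C)c2O)OC1=O.[Cr](=C=O)(=C=O)=C=O | intermediate
25 | yezoquinolide, 2-methyl-6-{(2E,6E)-3,7-dimethyl-8-[(2R)-4-(4-methylpent-3-en-1-yl)-5-oxo-2,5-dihydrofuran-2-yl]octa-2,6-dien-1-yl}cyclohexa-2,5-diene-1,4-dione | CC(C)=CCCC1=C[C@@H](C/C(C)=C/CC/C(C)=C/CC2=CC(=O)C=C(C)C2=O)OC1=O | target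

**Step count.** Total: 11 steps. Longest linear sequence: 9 steps (steps 1–6, 8, 9 and 11).

**Steps most likely to fail**

Step 11. On this late, polyfunctional substrate the carbene complex may oligomerise the terminal alkyne or stop before CO insertion, and the cerium work-up may over-oxidise or hydrate the trisubstituted alkenes. The fallback moves the annulation to the robust ester stage and builds the butenolide afterwards; it sets out from 9 and comes back at 25. Ester 9 and complex 22 (THF, 50 °C, then stirring in air) should give the phenol ethyl (4E,8E)-10-(2-hydroxy-5-methoxy-3-methylphenyl)-4,8-dimethyldeca-4,8-dienoate F1. Methylation (MeI, K2CO3, acetone) gives ethyl (4E,8E)-10-(2,5-dimethoxy-3-methylphenyl)-4,8-dimethyldeca-4,8-dienoate F2. Diisobutylaluminium hydride at −78 °C gives (4E,8E)-10-(2,5-dimethoxy-3-methylphenyl)-4,8-dimethyldeca-4,8-dienal F3. L-Proline and nitrosobenzene then give (2R,4E,8E)-2-(anilinooxy)-10-(2,5-dimethoxy-3-methylphenyl)-4,8-dimethyldeca-4,8-dienal F4, which is olefinated in the same pot with the potassium salt of 13 to methyl (2Z,4R,6E,10E)-4-(anilinooxy)-12-(2,5-dimethoxy-3-methylphenyl)-6,10-dimethyl-2-(4-methylpent-3-en-1-yl)dodeca-2,6,10-trienoate F5. Cu(OAc)2 in EtOH gives methyl (2Z,4R,6E,10E)-12-(2,5-dimethoxy-3-methylphenyl)-4-hydroxy-6,10-dimethyl-2-(4-methylpent-3-en-1-yl)dodeca-2,6,10-trienoate F6, which lactonises with catalytic TsOH to (5R)-5-[(2E,6E)-8-(2,5-dimethoxy-3-methylphenyl)-2,6-dimethylocta-2,6-dien-1-yl]-3-(4-methylpent-3-en-1-yl)furan-2(5H)-one F7. Brief oxidative demethylation with (NH4)2Ce(NO3)6 in MeCN/H2O at 0 °C, now on a purified, chromium-free arene, gives 25.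

Step 8. The α-anilinooxy aldehyde may self-condense or lose enantiopurity before it is olefinated, nitrosobenzene may be consumed by ene reaction with the trisubstituted alkenes, and Z-selectivity may erode in the mixed solvent. The fallback uses an isolable α-acyloxy aldehyde; it sets out from 10 and comes back at 17, bypassing steps 8 and 9. Dibenzoyl peroxide with (R)-α,α-diphenylprolinol trimethylsilyl ether (a steric-shielding catalyst, opposite facial sense to proline of the same configuration) in THF should give (2R,4E,8E)-4,8-dimethyl-1-oxododeca-4,8-dien-11-yn-2-yl benzoate F8. Still–Gennari olefination of the purified aldehyde with 13 (KN(SiMe3)2, 18-crown-6, THF, −78 °C) gives methyl (2Z,4R,6E,10E)-4-(benzoyloxy)-6,10-dimethyl-2-(4-methylpent-3-en-1-yl)tetradeca-2,6,10-trien-13-ynoate F9. Short methanolysis of the benzoate (K2CO3, MeOH, 0 °C, kept brief to avoid γ-epimerisation) frees hydroxy ester 16, which closes to 17.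

Step 6. The partial reduction may overshoot to the primary alcohol or stall at the aluminium hemiacetal, giving mixtures. The fallback is a full reduction and re-oxidation; it sets out from 9 and comes back at 10. LiAlH4 in Et2O at 0 °C gives (4E,8E)-4,8-dimethyldodeca-4,8-dien-11-yn-1-ol F10, and Dess–Martin periodinane with NaHCO3 in CH2Cl2 returns aldehyde 10.

Further compounds
F1 | step 11 | ethyl (4E,8E)-10-(2-hydroxy-5-methoxy-3-methylphenyl)-4,8-dimethyldeca-4,8-dienoate | CCOC(=O)CC/C(C)=C/CC/C(C)=C/Cc1cc(OC)cc(C)c1O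
F2 | step 11 | ethyl (4E,8E)-10-(2,5-dimethoxy-3-methylphenyl)-4,8-dimethyldeca-4,8-dienoate | CCOC(=O)CC/C(C)=C/CC/C(C)=C/Cc1cc(OC)cc(C)c1OC
F3 | step 11 | (4E,8E)-10-(2,5-dimethoxy-3-methylphenyl)-4,8-dimethyldeca-4,8-dienal | O=CCC/C(C)=C/CC/C(C)=C/Cc1cc(OC)cc(C)c1OC
F4 | step 11 | (2R,4E,8E)-2-(anilinooxy)-10-(2,5-dimethoxy-3-methylphenyl)-4,8-dimethyldeca-4,8-dienal | O=C[C@H](ONc1ccccc1)C/C(C)=C/CC/C(C)=C/Cc1cc(OC)cc(C)c1OC
F5 | step 11 | methyl (2Z,4R,6E,10E)-4-(anilinooxy)-12-(2,5-dimethoxy-3-methylphenyl)-6,10-dimethyl-2-(4-methylpent-3-en-1-yl)dodeca-2,6,10-trienoate | COC(=O)/C(CCC=C(C)C)=C\[C@H](ONc1ccccc1)C/C(C)=C/CC/C(C)=C/Cc1cc(OC)cc(C)c1OC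
F6 | step 11 | methyl (2Z,4R,6E,10E)-12-(2,5-dimethoxy-3-methylphenyl)-4-hydroxy-6,10-dimethyl-2-(4-methylpent-3-en-1-yl)dodeca-2,6,10-trienoate | COC(=O)/C(CCC=C(C)C)=C\[C@H](O)C/C(C)=C/CC/C(C)=C/Cc1cc(OC)cc(C)c1OC
F7 | step 11 | (5R)-5-[(2E,6E)-8-(2,5-dimethoxy-3-methylphenyl)-2,6-dimethylocta-2,6-dien-1-yl]-3-(4-methylpent-3-en-1-yl)furan-2(5H)-one | CC(C)=CCCC1=C[C@@H](C/C(C)=C/CC/C(C)=C/Cc2cc(OC)cc(C)c2OC)OC1=O
F8 | step 8 | (2R,4E,8E)-4,8-dimethyl-1-oxododeca-4,8-dien-11-yn-2-yl benzoate | O=C[C@H](OC(=O)c1ccccc1)C/C(C)=C/CC/C(C)=C/CC#C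
F9 | step 8 | methyl (2Z,4R,6E,10E)-4-(benzoyloxy)-6,10-dimethyl-2-(4-methylpent-3-en-1-yl)tetradeca-2,6,10-trien-13-ynoate | COC(=O)/C(CCC=C(C)C)=C\[C@H](OC(=O)c1ccccc1)C/C(C)=C/CC/C(C)=C/CC#C
F10 | step 6 | (4E,8E)-4,8-dimethyldodeca-4,8-dien-11-yn-1-ol | OCCC/C(C)=C/CC/C(C)=C/CC#C
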